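**Plan**

- Retrosynthesis: the last phenol is masked as a MOM ether and ring B is taken back to a cyclohex-4-ene-cis-1,2-diol carbonate. This is cut at C1'–C6' and C4'–C5', because ring B has oxygen on three neighbouring carbons (aryloxy at C1', hydroxyls at C5' and C6') and carbon at C3': a 1-aryloxy-3-alkylbutadiene (C1'–C4') plus a cis-dioxygenated C5'–C6' unit.
- The diene is cut at its terminal C=CH2 (carbonyl methylenation) and at the enol ether O–C bond (phenol plus ethynyl ketone). Both quaternary carbons go back to C3 of (2E,6E)-farnesol.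
- Forward: the ring A phenol (aryl–C3 bond by SN2' arylation of farnesyl phosphate) and the ynone (farnesol, epoxide, 1,2-shift, vinyl, ethynyl ketone) are joined and methylenated. A [4+2] cycloaddition with vinylene carbonate then closes ring B.
- Methanolysis, double Swern oxidation with enolisation to the arene, and MOM removal finish the route.
- Stereochemistry: the (R) centre on ring A comes from a chiral NHC–copper catalyst. The (S) centre on ring B comes from Sharpless epoxidation with D-(−)-tartrate, relayed by an anti siloxymethyl shift. The three CH centres of the cycloadduct disappear on aromatisation.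

Key step: step 18

Assumption: the chiral NHC–copper catalyst of step 6 is taken to follow the facial preference known for geranyl-type phosphates, so the ligand antipode that delivers (R) is used; D-(−)-diethyl tartrate is taken to give the (2R,3R) epoxide of an (E)-allylic alcohol and the siloxymethyl shift of step 10 to be anti.

**Ring A phenol**

Step 1
Reactants: 1 (2E,6E)-farnesol
Product: 2 (2E,6E)-farnesyl diethyl phosphate
Conditions: ClP(O)(OEt)2, pyridine, CH2Cl2, 0 °C
Reagents that add atoms: diethyl chlorophosphate, CCOP(=O)(Cl)OCC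
Why: Phosphorylation of a primary allylic alcohol with a chlorophosphate and an amine base leaves both alkene geometries intact and installs the leaving group for the later SN2' substitution.

Step 2
Reactants: 3 catechol
Product: 4 2-(methoxymethoxy)phenol
Conditions: MOMCl (1.0 equiv), i-Pr2NEt, CH2Cl2, 0 °C to rt
Reagents that add atoms: chloromethyl methyl ether, COCCl
Why: Williamson-type O-alkylation of a symmetric diphenol with one equivalent of the chloromethyl ether should give the mono-acetal, which is separable from diol and bis-ether by chromatography.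

Step 3
Reactants: 4 2-(methoxymethoxy)phenol
Product: 5 4-bromo-2-(methoxymethoxy)phenol
Conditions: NBS (1.0 equiv), MeCN, −20 to 0 °C
Reagents that add atoms: N-bromosuccinimide, O=C1CCC(=O)N1Br
Why: Electrophilic aromatic bromination should go para to the free hydroxyl, the stronger donor, so that bromine sits para to the oxygen destined for the diaryl ether and meta to the MOM ether.

Step 4
Reactants: 5 4-bromo-2-(methoxymethoxy)phenol
Product: 6 [4-bromo-2-(methoxymethoxy)phenoxy]triisopropylsilane
Conditions: TIPSCl, imidazole, DMF, rt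
Reagents that add atoms: chlorotriisopropylsilane, CC(C)[Si](Cl)(C(C)C)C(C)C
Why: Imidazole-mediated silylation of the phenol gives a bulky silyl ether that tolerates the acetate and methoxide bases of the next two steps and cannot migrate, since the neighbouring oxygen is an acetal.

Step 5
Reactants: 6 [4-bromo-2-(methoxymethoxy)phenoxy]triisopropylsilane
Product: 7 2-[3-(methoxymethoxy)-4-(triisopropylsilyloxy)phenyl]-5,5-dimethyl-1,3,2-dioxaborinane
Conditions: bis(neopentyl glycolato)diboron, PdCl2(dppf) (3 mol %), KOAc, 1,4-dioxane, 80 °C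
Reagents that add atoms: bis(neopentyl glycolato)diboron, CC1(C)COB(OC1)B1OCC(C)(C)CO1
Why: Miyaura borylation of an electron-rich aryl bromide under acetate base is compatible with the silyl ether and the acetal and gives the neopentyl glycol boronate suited to copper-catalysed allyl–aryl coupling.

Step 6
Reactants: 2 (2E,6E)-farnesyl diethyl phosphate; 7 2-[3-(methoxymethoxy)-4-(triisopropylsilyloxy)phenyl]-5,5-dimethyl-1,3,2-dioxaborinane
Product: 8 triisopropyl{2-(methoxymethoxy)-4-[(3R,6E)-3,7,11-trimethyldodeca-1,6,10-trien-3-yl]phenoxy}silane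
Conditions: CuCl (5 mol %), chiral hydroxy-bearing imidazolinium chloride (NHC precursor, 6 mol %), NaOMe (2 equiv), THF, 30 °C
Reagents that add atoms: none
Why: Copper-catalysed enantioselective allylic substitution (SN2') of a γ,γ-disubstituted (E)-allylic phosphate with an arylboronate, in which the aryl–copper species formed by boron-to-copper transmetalation attacks C3 of the farnesyl unit with transposition of the alkene, the chiral NHC ligand selecting the alkene face and so setting the (R) quaternary carbon.

Step 7
Reactants: 8 triisopropyl{2-(methoxymethoxy)-4-[(3R,6E)-3,7,11-trimethyldodeca-1,6,10-trien-3-yl]phenoxy}silane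
Product: 9 2-(methoxymethoxy)-4-[(3R,6E)-3,7,11-trimethyldodeca-1,6,10-trien-3-yl]phenol
Conditions: TBAF, THF, 0 °C
Reagents that add atoms: none
Why: Fluoride cleavage of the aryl silyl ether frees the phenol without touching the MOM acetal, the alkenes or the quaternary centre.

**Ethynyl ketone**

Step 8
Reactants: 1 (2E,6E)-farnesol
Product: 10 (2R,3R)-2,3-epoxyfarnesol
Conditions: Ti(OiPr)4 (10 mol %), D-(−)-diethyl tartrate (12 mol %), t-BuOOH, 4 Å molecular sieves, CH2Cl2, −20 °C
Reagents that add atoms: tert-butyl hydroperoxide, CC(C)(C)OO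
Why: Sharpless asymmetric epoxidation oxidises only the alkene of the allylic alcohol because the titanium tartrate complex binds the hydroxyl, and D-(−)-tartrate directs oxygen to the face that gives the (2R,3R) epoxide, which fixes both new stereocentres.

Step 9
Reactants: 10 (2R,3R)-2,3-epoxyfarnesol
Product: 11 (2R,3R)-2,3-epoxyfarnesyl tert-butyldimethylsilyl ether
Conditions: TBSCl, imidazole, CH2Cl2, 0 °C to rt
Reagents that add atoms: tert-butyldimethylsilyl chloride, CC(C)(C)[Si](C)(C)Cl
Why: Standard silylation of the primary alcohol supplies the siloxymethyl group that migrates in the next step.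

Step 10
Reactants: 11 (2R,3R)-2,3-epoxyfarnesyl tert-butyldimethylsilyl ether
Product: 12 (2R,5E)-2-[(tert-butyldimethylsilyloxy)methyl]-2,6,10-trimethylundeca-5,9-dienal
Conditions: MeAl(OC6H2-4-Br-2,6-t-Bu2)2 (20 mol %), CH2Cl2, −78 to −40 °C
Reagents that add atoms: none
Why: Lewis-acid-promoted semipinacol-type rearrangement of a 2,3-epoxy silyl ether, in which the bulky aluminium phenoxide opens the epoxide at the tertiary C3 and the siloxymethyl group shifts from C2 to C3 anti to the departing oxygen, so that the epoxide configuration is relayed with inversion at C3 to the (R) quaternary aldehyde.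

Step 11
Reactants: 12 (2R,5E)-2-[(tert-butyldimethylsilyloxy)methyl]-2,6,10-trimethylundeca-5,9-dienal
Product: 13 tert-butyl{[(2S,5E)-2-ethenyl-2,6,10-trimethylundeca-5,9-dien-1-yl]oxy}dimethylsilane
Conditions: Ph3PCH3Br, KN(SiMe3)2, THF, 0 °C to rt
Reagents that add atoms: methyltriphenylphosphonium bromide, C[P+](c1ccccc1)(c1ccccc1)c1ccccc1.[Br-]
Why: Wittig methylenation of an aldehyde without α-hydrogen, where neither epimerisation nor β-elimination of the silyloxy group can intervene, turns the formyl group into the vinyl group of the quaternary carbon, whose descriptor becomes (S) only through the change in CIP priorities.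

Step 12
Reactants: 13 tert-butyl{[(2S,5E)-2-ethenyl-2,6,10-trimethylundeca-5,9-dien-1-yl]oxy}dimethylsilane
Product: 14 (2S,5E)-2-ethenyl-2,6,10-trimethylundeca-5,9-dien-1-ol
Conditions: TBAF, THF, rt
Reagents that add atoms: none
Why: Fluoride desilylation of a primary silyl ether is reliable and leaves the triene untouched.

Step 13
Reactants: 14 (2S,5E)-2-ethenyl-2,6,10-trimethylundeca-5,9-dien-1-ol
Product: 15 (2S,5E)-2-ethenyl-2,6,10-trimethylundeca-5,9-dienal
Conditions: Dess–Martin periodinane, CH2Cl2, 0 °C to rt
Reagents that add atoms: none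
Why: Dess–Martin oxidation of the neopentyl primary alcohol gives an aldehyde that can neither enolise nor move its β,γ-alkene into conjugation, so the stereocentre is safe.

Step 14
Reactants: 15 (2S,5E)-2-ethenyl-2,6,10-trimethylundeca-5,9-dienal
Product: 16 (4S,7E)-4-ethenyl-4,8,12-trimethyltrideca-7,11-dien-1-yn-3-ol (both C3 epimers)
Conditions: HC≡CMgBr, THF, −20 to 0 °C
Reagents that add atoms: ethynylmagnesium bromide, C#C[Mg]Br
Why: Grignard 1,2-addition of the small ethynyl nucleophile to a non-enolisable aldehyde should be clean, and the new carbinol centre, formed without control, is removed in the next step.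

Step 15
Reactants: 16 (4S,7E)-4-ethenyl-4,8,12-trimethyltrideca-7,11-dien-1-yn-3-ol
Product: 17 (4S,7E)-4-ethenyl-4,8,12-trimethyltrideca-7,11-dien-1-yn-3-one
Conditions: Dess–Martin periodinane, CH2Cl2, 0 °C
Reagents that add atoms: none
Why: Dess–Martin oxidation of the secondary propargylic alcohol gives the ethynyl ketone under neutral conditions and erases the carbinol centre.

**Union, ring B and end game**

Step 16
Reactants: 9 2-(methoxymethoxy)-4-[(3R,6E)-3,7,11-trimethyldodeca-1,6,10-trien-3-yl]phenol; 17 (4S,7E)-4-ethenyl-4,8,12-trimethyltrideca-7,11-dien-1-yn-3-one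
Product: 18 (1E,4S,7E)-4-ethenyl-1-{2-(methoxymethoxy)-4-[(3R,6E)-3,7,11-trimethyldodeca-1,6,10-trien-3-yl]phenoxy}-4,8,12-trimethyltrideca-1,7,11-trien-3-one
Conditions: DABCO (10 mol %), CH2Cl2, 0 °C to rt
Reagents that add atoms: none
Why: Amine-catalysed oxa-Michael addition of a phenol to a terminal ynone, running through a β-ammonium enone that the phenoxide substitutes by addition–elimination, should give the thermodynamically preferred (E)-β-aryloxy enone.

Step 17
Reactants: 18 (1E,4S,7E)-4-ethenyl-1-{2-(methoxymethoxy)-4-[(3R,6E)-3,7,11-trimethyldodeca-1,6,10-trien-3-yl]phenoxy}-4,8,12-trimethyltrideca-1,7,11-trien-3-one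
Product: 19 1-{[(1E,4S,7E)-4-ethenyl-4,8,12-trimethyl-3-methylidenetrideca-1,7,11-trien-1-yl]oxy}-2-(methoxymethoxy)-4-[(3R,6E)-3,7,11-trimethyldodeca-1,6,10-trien-3-yl]benzene (the (E)-1-aryloxy-3-alkylbuta-1,3-diene)
Conditions: Cp2TiMe2 (2.5 equiv), toluene, 70 °C, dark
Reagents that add atoms: dimethyltitanocene (Cp2TiMe2), C[Ti+2]C.c1cc[cH-]c1.c1cc[cH-]c1
Why: Petasis methylenation, in which the non-basic titanium methylidene generated thermally from Cp2TiMe2 converts hindered ketones and vinylogous esters into 1,1-disubstituted alkenes through an oxatitanacyclobutane, should turn the carbonyl into the terminal methylene of the diene without isomerising the (E) enol ether.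

Step 18
Reactants: 19 the (E)-1-aryloxy-3-alkylbuta-1,3-diene; 20 vinylene carbonate
Product: 21 cis-fused 4-aryloxy-6-alkyl-3a,4,7,7a-tetrahydro-1,3-benzodioxol-2-one (aryloxy = ring A with its (R) side chain, alkyl = the (S) side chain; endo adduct with the three ring oxygens cis, drawn as one of two facial isomers, all ring isomers carried on together)
Conditions: 20 (10 equiv), BHT (5 mol %), toluene, sealed tube, 155 °C
Reagents that add atoms: none
Why: This is a thermal, concerted, suprafacial [4+2] Diels–Alder cycloaddition, the closest known reaction type being the addition of vinylene carbonate to 1-acyloxy- and 1-alkoxybutadienes. Ring B is closed as a six-membered carbocycle by intermolecular [4+2] annulation in which the C1'–C6' and C4'–C5' bonds form in the same step. The three new CH stereocentres (C1', C5', C6') are governed only by the cis geometry of the dienophile (C5'/C6' cis) and the endo preference (aryloxy at C1' cis to the carbonate), the remote quaternary carbons giving no facial bias, and none of this matters because all three centres are erased on aromatisation. The selectivity that is needed is chemoselectivity for the conjugated diene over the six isolated alkenes, which the raised HOMO of the 1-aryloxy-3-alkyl diene and the bulky quaternary substituent on the internal diene carbon (favouring the s-cis conformer) should secure. The symmetric dienophile removes any regiochemical question, the aryloxy oxygen already sits on the carbon that becomes C1', and BHT suppresses radical polymerisation of the excess dienophile.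

Step 19
Reactants: 21 the cyclohexene carbonate cycloadduct
Product: 22 (1,2-cis)-3-aryloxy-5-alkylcyclohex-4-ene-1,2-diol (substituents as in 21)
Conditions: K2CO3 (0.3 equiv), MeOH, 0 °C to rt
Reagents that add atoms: none
Why: Base-catalysed transesterification of the cyclic carbonate with methanol releases the cis-diol under conditions that leave the allylic aryl ether and the MOM acetal alone.

Step 20
Reactants: 22 the cyclohexene cis-diol
Product: 24 3-{2-(methoxymethoxy)-4-[(3R,6E)-3,7,11-trimethyldodeca-1,6,10-trien-3-yl]phenoxy}-5-[(3S,6E)-3,7,11-trimethyldodeca-1,6,10-trien-3-yl]benzene-1,2-diol, via cyclohex-4-ene-1,2-dione 23 (not isolated)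
Conditions: (COCl)2, DMSO, CH2Cl2, −78 °C; then Et3N, −78 to 0 °C, argon
Reagents that add atoms: none
Why: Swern oxidation of both secondary alcohols should give the cyclohex-4-ene-1,2-dione, which under the amine base enolises toward C1' and C4' to the catechol, the gain of aromaticity driving the tautomerisation and removing the three ring CH centres.

Step 21
Reactants: 24 the MOM-protected diaryl ether catechol
Product: 25 3-{2-hydroxy-4-[(3R,6E)-3,7,11-trimethyldodeca-1,6,10-trien-3-yl]phenoxy}-5-[(3S,6E)-3,7,11-trimethyldodeca-1,6,10-trien-3-yl]benzene-1,2-diol (CNP0230356.1)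
Conditions: HCl (0.5 M in MeOH), THF, 0 °C to rt, argon
Reagents that add atoms: none
Why: Acid-catalysed transacetalisation of the aryl MOM ether to methanol, run dilute and cold so that the trisubstituted alkenes are not protonated, should free the last phenol while the quaternary centres, which carry no leaving group, stay fixed.

**Compound list**

1 | (2E,6E)-farnesol | CC(C)=CCC/C(C)=C/CC/C(C)=C/CO | starting material
2 | (2E,6E)-farnesyl diethyl phosphate | CC(C)=CCC/C(C)=C/CC/C(C)=C/COP(=O)(OCC)OCC | intermediate
3 | catechol | Oc1ccccc1O | starting material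
4 | 2-(methoxymethoxy)phenol | COCOc1ccccc1O | intermediate
5 | 4-bromo-2-(methoxymethoxy)phenol | COCOc1cc(Br)ccc1O | intermediate
6 | [4-bromo-2-(methoxymethoxy)phenoxy]triisopropylsilane | COCOc1cc(Br)ccc1O[Si](C(C)C)(C(C)C)C(C)C | intermediate
7 | 2-[3-(methoxymethoxy)-4-(triisopropylsilyloxy)phenyl]-5,5-dimethyl-1,3,2-dioxaborinane | COCOc1cc(B2OCC(C)(C)CO2)ccc1O[Si](C(C)C)(C(C)C)C(C)C | intermediate
8 | triisopropyl{2-(methoxymethoxy)-4-[(3R,6E)-3,7,11-trimethyldodeca-1,6,10-trien-3-yl]phenoxy}silane | COCOc1cc([C@@](C)(C=C)CC/C=C(\C)CCC=C(C)C)ccc1O[Si](C(C)C)(C(C)C)C(C)C | intermediate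
9 | 2-(methoxymethoxy)-4-[(3R,6E)-3,7,11-trimethyldodeca-1,6,10-trien-3-yl]phenol (ring A phenol) | COCOc1cc([C@@](C)(C=C)CC/C=C(\C)CCC=C(C)C)ccc1O | intermediate
10 | (2R,3R)-2,3-epoxyfarnesol | CC(C)=CCC/C(C)=C/CC[C@@]1(C)O[C@@H]1CO | intermediate
11 | (2R,3R)-2,3-epoxyfarnesyl tert-butyldimethylsilyl ether | CC(C)=CCC/C(C)=C/CC[C@@]1(C)O[C@@H]1CO[Si](C)(C)C(C)(C)C | intermediate
12 | (2R,5E)-2-[(tert-butyldimethylsilyloxy)methyl]-2,6,10-trimethylundeca-5,9-dienal | O=C[C@@](C)(CO[Si](C)(C)C(C)(C)C)CC/C=C(\C)CCC=C(C)C | intermediate
13 | tert-butyl{[(2S,5E)-2-ethenyl-2,6,10-trimethylundeca-5,9-dien-1-yl]oxy}dimethylsilane | C=C[C@@](C)(CO[Si](C)(C)C(C)(C)C)CC/C=C(\C)CCC=C(C)C | intermediate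
14 | (2S,5E)-2-ethenyl-2,6,10-trimethylundeca-5,9-dien-1-ol | C=C[C@@](C)(CO)CC/C=C(\C)CCC=C(C)C | intermediate
15 | (2S,5E)-2-ethenyl-2,6,10-trimethylundeca-5,9-dienal | C=C[C@@](C)(C=O)CC/C=C(\C)CCC=C(C)C | intermediate
16 | (4S,7E)-4-ethenyl-4,8,12-trimethyltrideca-7,11-dien-1-yn-3-ol (both C3 epimers) | C#CC(O)[C@](C)(C=C)CC/C=C(\C)CCC=C(C)C | intermediate
17 | (4S,7E)-4-ethenyl-4,8,12-trimethyltrideca-7,11-dien-1-yn-3-one | C#CC(=O)[C@](C)(C=C)CC/C=C(\C)CCC=C(C)C | intermediate
18 | (E)-β-aryloxy enone (see step 16) | O=C(/C=C/Oc1ccc([C@@](C)(C=C)CC/C=C(\C)CCC=C(C)C)cc1OCOC)[C@](C)(C=C)CC/C=C(\C)CCC=C(C)C | intermediate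
19 | (E)-1-aryloxy-3-alkylbuta-1,3-diene (see step 17) | C=C(/C=C/Oc1ccc([C@@](C)(C=C)CC/C=C(\C)CCC=C(C)C)cc1OCOC)[C@](C)(C=C)CC/C=C(\C)CCC=C(C)C | intermediate
20 | vinylene carbonate | O=C1OC=CO1 | starting material
21 | endo cyclohexene carbonate cycloadduct (one facial isomer drawn) | O=C1O[C@H]2CC([C@](C)(C=C)CC/C=C(\C)CCC=C(C)C)=C[C@@H](Oc3ccc([C@@](C)(C=C)CC/C=C(\C)CCC=C(C)C)cc3OCOC)[C@H]2O1 | intermediate
22 | (1,2-cis)-3-aryloxy-5-alkylcyclohex-4-ene-1,2-diol (one isomer drawn) | O[C@H]1CC([C@](C)(C=C)CC/C=C(\C)CCC=C(C)C)=C[C@@H](Oc2ccc([C@@](C)(C=C)CC/C=C(\C)CCC=C(C)C)cc2OCOC)[C@H]1O | intermediate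
23 | 3-aryloxy-5-alkylcyclohex-4-ene-1,2-dione (formed in the flask in step 20, C3 epimers) | O=C1CC([C@](C)(C=C)CC/C=C(\C)CCC=C(C)C)=CC(Oc2ccc([C@@](C)(C=C)CC/C=C(\C)CCC=C(C)C)cc2OCOC)C1=O | intermediate
24 | MOM ether of the target at the ring A hydroxyl | COCOc1cc([C@@](C)(C=C)CC/C=C(\C)CCC=C(C)C)ccc1Oc1cc([C@](C)(C=C)CC/C=C(\C)CCC=C(C)C)cc(O)c1O | intermediate
25 | CNP0230356.1 | C=C[C@@](C)(CC/C=C(\C)CCC=C(C)C)c1ccc(Oc2cc([C@](C)(C=C)CC/C=C(\C)CCC=C(C)C)cc(O)c2O)c(O)c1 | target

**Step count**

Total: 21 steps. Longest linear sequence: 14 steps (1 to 25 through steps 8–21).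

**Steps most likely to fail**

Step 18. The cycloaddition may be slower than the thermal loss of the diene: radical polymerisation of the dienophile, oligomerisation of the electron-rich diene, or acid-induced loss of its aryloxy group could consume material before the ring closes. The fallback sets out from diene 19 and uses a more electrophilic cis-dioxygenated dienophile at the dione oxidation level, 4,5-dichloro-1,3-dioxol-2-one (O=C1OC(Cl)=C(Cl)O1), in toluene at 90–110 °C. The same C1'–C6' and C4'–C5' bonds form and the same ring closes, giving the dichloro carbonate cycloadduct F1. Mild hydrolysis (NaHCO3, aqueous THF, rt) should unmask the 1,2-dione 23, which enolises to the catechol. The fallback rejoins the route at 24, and steps 19 and 20 are no longer needed.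

Step 17. Methylenation of the hindered vinylogous-ester carbonyl may stay incomplete at the temperature needed to generate the titanium methylidene, while the enol ether degrades or the terminal vinyl groups divert the methylidene. The fallback sets out from enone 18 and replaces the metallacycle route by a Peterson olefination. Me3SiCH2Li with anhydrous CeCl3 (THF, −78 °C) should add 1,2 to the ketone to give the β-hydroxysilane F2. KH in THF at 0 °C then induces syn elimination under basic conditions that spare the enol ether. The fallback rejoins at diene 19.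

Step 6. The aryl–copper species may discriminate poorly between methyl and methylene at the γ-carbon, or leak to α-substitution, giving ring A material of insufficient enantiomeric purity that would show up at the end as a hard-to-separate diastereomer. The fallback sets out from phosphate 2 and boronate 7 and gives up catalyst control in favour of resolution. The same γ-selective allyl–aryl coupling with an achiral catalyst (CuCl, 1,3-dimesitylimidazolium chloride, NaOMe, THF) gives the racemic silyl ether F3. TBAF gives the racemic phenol F4. Preparative chromatography on a chiral stationary phase (cellulose carbamate, supercritical CO2 with MeOH) separates the antipodes, and the (R) enantiomer is identified by comparison with material from the catalytic route. The fallback rejoins at phenol 9; partly enriched material from step 6 can be upgraded the same way.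

**Further compounds**

F1 | step 18 | cis-fused 3a,7a-dichloro-4-aryloxy-6-alkyl-3a,4,7,7a-tetrahydro-1,3-benzodioxol-2-one (ring isomers) | O=C1OC2(Cl)CC([C@](C)(C=C)CC/C=C(\C)CCC=C(C)C)=CC(Oc3ccc([C@@](C)(C=C)CC/C=C(\C)CCC=C(C)C)cc3OCOC)C2(Cl)O1
F2 | step 17 | β-hydroxysilane from 1,2-addition of Me3SiCH2Li to 18 (carbinol epimers) | C[Si](C)(C)CC(O)(/C=C/Oc1ccc([C@@](C)(C=C)CC/C=C(\C)CCC=C(C)C)cc1OCOC)[C@](C)(C=C)CC/C=C(\C)CCC=C(C)C
F3 | step 6 | racemic triisopropyl{2-(methoxymethoxy)-4-[(6E)-3,7,11-trimethyldodeca-1,6,10-trien-3-yl]phenoxy}silane | COCOc1cc(C(C)(C=C)CC/C=C(\C)CCC=C(C)C)ccc1O[Si](C(C)C)(C(C)C)C(C)C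
F4 | step 6 | racemic 2-(methoxymethoxy)-4-[(6E)-3,7,11-trimethyldodeca-1,6,10-trien-3-yl]phenol | COCOc1cc(C(C)(C=C)CC/C=C(\C)CCC=C(C)C)ccc1O
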